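# Proposed total synthesis of Selaginellin U (14)

## The problem

Selaginellin U (14) has no stereocentre, so nothing in it can or need direct anything in three dimensions; the difficulties are regiochemistry, crowding and oxidation level. The core is a 1,2,3,4-tetrasubstituted benzene (ring A) with a methyl group at C1, a 4-hydroxyphenyl group (ring B) at C4 and a (4-hydroxyphenyl)ethynyl group (ring E on the triple bond) at C6. Between them, C5 carries the exocyclic carbon C7. C7 is bound to a 4-hydroxyphenyl ring (ring C) and, through a double bond, to a cyclohexa-2,5-dienone (ring D), so it is a triaryl carbon with both ortho positions of ring A occupied. Any bond to C7 must therefore be made in a pocket between ring B and the alkyne. The quinone methide is an electrophile and has to be unveiled last. The electron-rich diaryl alkyne rules out hydrogenation and is at risk from strong electrophiles, hydrogen halides and indiscriminate oxidants. The four phenolic oxygens must stay masked, here as methyl ethers, until the end. The enabling feature is that C7 sits at the carbocation oxidation level and that rings C and D are the same 4-oxygenated aryl group in two tautomeric forms. Its reduced form is a diarylmethane CH2, doubly benzylic and para-methoxy-activated, from which electrons can be removed at an anode to give a cation that an unfunctionalised anisole can capture.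

## Retrosynthesis

**Oxidation level and protecting groups (14 ⇒ 13 ⇒ 12).** No skeletal bond is cut. The C7=ring D double bond is traced back to a C7–H bond plus a phenol in the leuco tetraphenol 13, and the four hydroxyl groups of 13 to the methyl ethers of 12. Arriving at C7 as a carbinol would save the oxidant, but only carbonyl addition delivers a carbinol, whereas the triarylmethane C–H is exactly what the key step produces. The forward reactions must cleave four aryl methyl ethers without touching the alkyne, then remove hydride from C7 and no other position.

**The bond from C7 to ring D (12 ⇒ 9 + 10, through cation 11).** The bond from C7 to the para carbon of one oxygenated ring is cut, giving diarylmethane 9 and anisole (10). The forward reaction is anodic oxidation of the C7 methylene of 9 to the pooled diarylcarbenium ion 11, followed by Friedel–Crafts capture.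
- The neighbouring cuts are less attractive. Cutting C7–ring A asks a ring A nucleophile between two ortho substituents to add to a benzophenone. Cutting at a ketone or ester asks aryl nucleophiles to reach a carbonyl buried between ring B and the alkyne.
- The cation is planar and is attacked by a small, flat arene, and the third aryl group needs no prior functionalisation.
- Precursor 9 lacks one aryl ring and carries C7 as a plain CH2.
- The forward step must oxidise only the doubly benzylic position, and the cation must wait for anisole without closing onto ring B or the alkyne.

**The alkyne (9 ⇒ 7 + 8).** The C6–C(sp) bond is cut to aryl bromide 7 and 4-ethynylanisole (8). Installing the alkyne after the electrolysis would keep the tolane away from the anode, but the bromide would then sit next to a diarylmethyl group and be harder to couple; that order is kept as the fallback. Installing it before the benzylic chemistry would place an alkyne ortho to a benzylic alcohol or halide. The forward Sonogashira coupling must insert palladium into a C–Br bond flanked by the methyl group and the CH2 group.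

**The bond from C7 to ring C (7 ⇒ 5 + 6).** The C7–ring C bond is cut to benzyl bromide 5 and 4-methoxyphenylboronic acid (6). A Friedel–Crafts benzylation of anisole with 5 would raise ortho/para and polyalkylation issues and could close a fluorene onto ring B. The cross-coupling fixes the site of bond formation. It must select the benzylic C–Br bond over the aryl C–Br bond, which the crowding of the latter supports.

**Adjusting C7 (5 ⇒ 4 ⇒ 3).** The bromide of 5 is traced to alcohol 4 and this to carboxylic acid 3. No carbon is added; the carboxyl carbon that directed the first bond becomes C7. The reduction must spare the aryl bromide.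

**The bond from C4 to ring B (3 ⇒ 1 + 2).** The biaryl bond is cut to 2-bromo-3-methylbenzoic acid (1) and 4-iodoanisole (2). In 1 the methyl group, the halogen for the alkyne and the carbon for C7 already stand in sequence, and the carboxylate has only one free ortho C–H. A directed C–H arylation can therefore give only the required isomer, without a second halogen or a boron group on ring A. The catalyst must leave the C–Br bond alone.

## Roads not taken

**Alternative 1:** The cut runs through ring A itself. Bonds C1–C2 and C4–C5 are broken to give the 1,3-bis(silyloxy)diene A1, derived from methyl 3-oxopentanoate, and the ketoacetal A2. In the forward sense TiCl4 would let the diene terminus attack the acetal carbon and its central carbon close by aldol reaction onto the aryl ketone. Loss of methanol and water would give salicylate A3, with methyl, ring B, the ester (future C7) and a phenol (future alkyne site) on the correct carbons.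
- Merits: the regiochemistry is written into two acyclic partners and no directing group is needed. The phenol becomes an aryl triflate ortho to an ester, a better Sonogashira partner than the crowded bromide 7. In this respect this road is superior.
- Weak points: A1 and A2 both have to be prepared, so about five operations are spent before A3 exists. C7 arrives as an ester between two ortho substituents and must accept two aryl nucleophiles. A tertiary alkoxide next to the alkyne invites ring closure onto the triple bond.
- Comparison: against the easier alkynylation the chosen plan sets a purchased ring A, a shorter sequence and a C7 that never has to be attacked as a carbonyl.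

**Alternative 2:** The cut is the C4–ring B bond. The forward key step is palladation of the only free ortho C–H of acid 1 under Pd(OAc)2/AgOAc and coupling with 2, giving A4, which is the same substance as 3. The chosen plan opens with this very reaction, so the two roads are identical here and part only in what is made of the carboxyl carbon.
- Merits: taken as the strategic step, the arylation would be followed by esterification, double addition of an aryl organometallic to give bromo carbinol A5, alkynylation and ether cleavage. The carbinol already holds the oxidation level of 14, so no oxidation step is needed and the sequence is about two steps shorter. On step count this road is better.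
- Weak points: the ester is flanked by bromine and ring B, and the benzophenone formed by the first addition is twisted and shielded. The second addition is therefore the weak link, and halogen–metal exchange at the ortho C–Br bond competes with it. The tertiary alcohol must then survive a coupling next to it.
- Comparison: the chosen plan pays two extra steps so that both aryl groups on C7 arrive by reactions that tolerate crowding, namely coupling at a primary benzylic bromide and capture of a planar cation. The two rings also enter separately, which opens congeners with different aryl groups.

**Alternative 3:** The cut removes ring A bonds C1–C6 and C4–C5. Enyne A6 supplies C1 to C4 with the methyl group and ring B. The ester-bearing triple bond of diyne A7 supplies C5 and C6, and its second triple bond survives as the arylethynyl group. In the forward sense Pd(PPh3)4 would mediate a [4+2] benzannulation to benzoate A8.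
- Merits: ring A is assembled with all four substituents, alkyne included, in one step. This is the most convergent of the four plans and the shortest on paper.
- Weak points: an enyne substituted at both termini is the least reactive class for this benzannulation, and its self-dimerisation competes. Nothing in A7 guarantees that the ester-bearing triple bond reacts rather than the aryl-bearing one, or that it adds in the orientation that puts the ester next to ring B. A8 still presents the buried-ester problem of Alternative 2, now with an alkyne ortho to the carbonyl.
- Comparison: the chosen plan sets against this convergence steps whose site selectivity is fixed by the substrate. There is one free ortho C–H in 1 and one doubly benzylic CH2 in 9.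

Key step: step 6

Remark on the chemistry: rings C and D of 14 exchange roles by phenol/quinone methide tautomerism, so the route treats them as two identical 4-oxygenated aryl groups and the leuco compound 13 can give only one quinone methide. Compounds 1, 2, 6, 8 and 10 are taken to be commercial.

## Route

Step 1
Reactants: 1 2-bromo-3-methylbenzoic acid; 2 4-iodoanisole
Product: 3 2-bromo-6-(4-methoxyphenyl)-3-methylbenzoic acid
Conditions: Pd(OAc)2 (5 mol %), AgOAc (1.3 equiv), AcOH, 110 °C
Reagents that add atoms: none
Why: Carboxylate-directed ortho C–H arylation: the carboxylate guides divalent palladium to the only free ortho C–H of 1 (the future C4 of ring A), the palladacycle adds the aryl iodide to reach tetravalent palladium, and reductive elimination forms the C4–ring B bond. Since no zerovalent palladium lies on the cycle, the C–Br bond should stay intact, and AgOAc removes the iodide.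

Step 2
Reactants: 3 2-bromo-6-(4-methoxyphenyl)-3-methylbenzoic acid
Product: 4 [2-bromo-6-(4-methoxyphenyl)-3-methylphenyl]methanol
Conditions: BH3·THF, THF, 0 °C to reflux; MeOH quench
Reagents that add atoms: none
Why: Borane reduction of a carboxylic acid through its acyloxyborane, a pathway that is little affected by the two ortho substituents and that leaves the aryl bromide and the methyl ether untouched.

Step 3
Reactants: 4 [2-bromo-6-(4-methoxyphenyl)-3-methylphenyl]methanol
Product: 5 2-bromo-3-(bromomethyl)-4-(4-methoxyphenyl)-1-methylbenzene
Conditions: PBr3, CH2Cl2, 0 °C
Reagents that add atoms: phosphorus tribromide, BrP(Br)Br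
Why: Conversion of a primary benzylic alcohol into the bromide by bromide displacement of its phosphite ester. The low temperature keeps a free benzylic cation, and with it ring closure onto ring B, out of play.

Step 4
Reactants: 5 2-bromo-3-(bromomethyl)-4-(4-methoxyphenyl)-1-methylbenzene; 6 4-methoxyphenylboronic acid
Product: 7 2-bromo-3-(4-methoxybenzyl)-4-(4-methoxyphenyl)-1-methylbenzene
Conditions: Pd(PPh3)4 (5 mol %), Na2CO3, DME/H2O, 80 °C
Reagents that add atoms: none
Why: Suzuki–Miyaura coupling at a benzylic sp3 bromide: zerovalent palladium inserts into the benzylic C–Br bond far faster than into the aryl C–Br bond flanked by the methyl and CH2 groups. Only the C7–ring C bond should form, and the aryl bromide is kept for step 5.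

Step 5
Reactants: 7 2-bromo-3-(4-methoxybenzyl)-4-(4-methoxyphenyl)-1-methylbenzene; 8 4-ethynylanisole
Product: 9 2-(4-methoxybenzyl)-1-(4-methoxyphenyl)-3-[(4-methoxyphenyl)ethynyl]-4-methylbenzene
Conditions: PdCl2(MeCN)2 (3 mol %), XPhos, Cs2CO3, MeCN, 80 °C
Reagents that add atoms: none
Why: Copper-free Sonogashira coupling: zerovalent palladium carrying the bulky biarylphosphine XPhos undergoes oxidative addition into the di-ortho-substituted aryl bromide, and the absence of copper suppresses oxidative dimerisation of the electron-rich alkyne 8. Cs2CO3 is far too weak a base to deprotonate the diarylmethane CH2.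

Step 6
Reactants: 9 2-(4-methoxybenzyl)-1-(4-methoxyphenyl)-3-[(4-methoxyphenyl)ethynyl]-4-methylbenzene; 10 anisole
Product: 12 2-[bis(4-methoxyphenyl)methyl]-1-(4-methoxyphenyl)-3-[(4-methoxyphenyl)ethynyl]-4-methylbenzene, via diarylcarbenium tetrafluoroborate 11 (not isolated)
Conditions: divided cell, carbon-felt anode, Pt cathode with TfOH in the cathode chamber, Bu4NBF4, CH2Cl2, −78 °C, constant current, 2.2 F/mol; then anisole (5 equiv), −78 to −40 °C; Et3N
Reagents that add atoms: none
Why: Anodic electron transfer gives a radical cation whose hole can move among the three anisyl chromophores; in the nucleophile-free medium the only fast irreversible exit is loss of a proton from the doubly benzylic C7, and the diarylmethyl radical so formed is oxidised at once to carbenium ion 11, which accumulates as its tetrafluoroborate at −78 °C. With the current off, anisole (10) attacks C7 through its para carbon in a Friedel–Crafts substitution and loss of a proton gives 12. The closest known reaction type is the cation-pool oxidation of diarylmethanes to diarylcarbenium ions with capture by an arene. No ring is closed and no stereocentre arises, because C7 of 12 carries two identical 4-methoxyphenyl groups. Site selectivity of the oxidation rests on C7 being the only doubly benzylic, para-methoxy-activated position, whereas the C1 methyl group sits on the unoxygenated ring A. Chemoselectivity of the capture rests on geometry: ring B can reach C7 only through a carbon meta to its methoxy group, and the alkyne would have to close a four-membered ring or a five-membered ring with an endocyclic vinyl cation, so intermolecular attack by excess anisole should win. The para positions of all anisyl rings of 9 are blocked, which slows self-condensation of 9 with 11, and the bulk of the cation secures para over ortho attack on anisole. Because 10 and 12 never face the anode under current, over-oxidation of the triarylmethane is excluded.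

Step 7
Reactants: 12 2-[bis(4-methoxyphenyl)methyl]-1-(4-methoxyphenyl)-3-[(4-methoxyphenyl)ethynyl]-4-methylbenzene
Product: 13 4,4'-{[6-(4-hydroxyphenyl)-2-[(4-hydroxyphenyl)ethynyl]-3-methylphenyl]methylene}diphenol
Conditions: BBr3 (8 equiv), CH2Cl2, −78 to 0 °C; then MeOH, H2O
Reagents that add atoms: none
Why: Lewis acid cleavage of aryl methyl ethers: each ether forms an oxonium–borane adduct that bromide demethylates, and hydrolysis frees the four phenols. Diaryl alkynes and the triarylmethane C–H tolerate BBr3 at or below 0 °C.

Step 8
Reactants: 13 4,4'-{[6-(4-hydroxyphenyl)-2-[(4-hydroxyphenyl)ethynyl]-3-methylphenyl]methylene}diphenol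
Product: 14 Selaginellin U, 4-[(4-hydroxyphenyl){6-(4-hydroxyphenyl)-2-[(4-hydroxyphenyl)ethynyl]-3-methylphenyl}methylidene]cyclohexa-2,5-dien-1-one
Conditions: DDQ (1.05 equiv), 1,4-dioxane, rt
Reagents that add atoms: none
Why: Dehydrogenation of a leuco 4-hydroxytriarylmethane to the fuchsone-type quinone methide: DDQ abstracts hydride from C7, which two para-hydroxyaryl groups activate, and the hydroxytrityl cation loses a phenolic proton. Rings C and D are interchangeable, so a single product can form, and one equivalent of oxidant limits attack on the remaining phenols.

## Compound list

1 | 2-bromo-3-methylbenzoic acid | Cc1cccc(C(=O)O)c1Br | starting material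
2 | 4-iodoanisole | COc1ccc(I)cc1 | starting material
3 | 2-bromo-6-(4-methoxyphenyl)-3-methylbenzoic acid | Cc1ccc(-c2ccc(OC)cc2)c(C(=O)O)c1Br | intermediate
4 | [2-bromo-6-(4-methoxyphenyl)-3-methylphenyl]methanol | Cc1ccc(-c2ccc(OC)cc2)c(CO)c1Br | intermediate
5 | 2-bromo-3-(bromomethyl)-4-(4-methoxyphenyl)-1-methylbenzene | Cc1ccc(-c2ccc(OC)cc2)c(CBr)c1Br | intermediate
6 | 4-methoxyphenylboronic acid | COc1ccc(B(O)O)cc1 | starting material
7 | 2-bromo-3-(4-methoxybenzyl)-4-(4-methoxyphenyl)-1-methylbenzene | Cc1ccc(-c2ccc(OC)cc2)c(Cc2ccc(OC)cc2)c1Br | intermediate
8 | 4-ethynylanisole | COc1ccc(C#C)cc1 | starting material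
9 | 2-(4-methoxybenzyl)-1-(4-methoxyphenyl)-3-[(4-methoxyphenyl)ethynyl]-4-methylbenzene | Cc1ccc(-c2ccc(OC)cc2)c(Cc2ccc(OC)cc2)c1C#Cc1ccc(OC)cc1 | intermediate
10 | anisole | COc1ccccc1 | starting material
11 | [6-(4-methoxyphenyl)-2-[(4-methoxyphenyl)ethynyl]-3-methylphenyl](4-methoxyphenyl)methylium tetrafluoroborate | Cc1ccc(-c2ccc(OC)cc2)c([CH+]c2ccc(OC)cc2)c1C#Cc1ccc(OC)cc1.F[B-](F)(F)F | intermediate
12 | 2-[bis(4-methoxyphenyl)methyl]-1-(4-methoxyphenyl)-3-[(4-methoxyphenyl)ethynyl]-4-methylbenzene | Cc1ccc(-c2ccc(OC)cc2)c(C(c2ccc(OC)cc2)c2ccc(OC)cc2)c1C#Cc1ccc(OC)cc1 | intermediate
13 | 4,4'-{[6-(4-hydroxyphenyl)-2-[(4-hydroxyphenyl)ethynyl]-3-methylphenyl]methylene}diphenol | Cc1ccc(-c2ccc(O)cc2)c(C(c2ccc(O)cc2)c2ccc(O)cc2)c1C#Cc1ccc(O)cc1 | intermediate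
14 | Selaginellin U, 4-[(4-hydroxyphenyl){6-(4-hydroxyphenyl)-2-[(4-hydroxyphenyl)ethynyl]-3-methylphenyl}methylidene]cyclohexa-2,5-dien-1-one | Cc1ccc(-c2ccc(O)cc2)c(C(=C2C=CC(=O)C=C2)c2ccc(O)cc2)c1C#Cc1ccc(O)cc1 | target

## Step count and risks

Total step count: 8. Longest linear sequence: 8 steps, from 1 to 14.

**Step 6 (key step).**
- What may go wrong: the radical cation may react at the tolane or the biaryl chromophore by radical-cation coupling and oligomerisation before the C7 proton is lost. The pooled cation may decay during the electrolysis by ring closure onto ring B. During capture, hydride transfer from the product to cation still present may compete.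
- Fallback: this keeps the same C7–aryl bond and the same kind of cation but makes the cation by ionising a C–O bond, with no electrode and no alkyne present. It sets out from 4 and returns at 12. Alcohol 4 would be oxidised with MnO2 in CH2Cl2 to 2-bromo-6-(4-methoxyphenyl)-3-methylbenzaldehyde F1. Addition of 4-methoxyphenylmagnesium bromide in THF at 0 °C should give racemic [2-bromo-6-(4-methoxyphenyl)-3-methylphenyl](4-methoxyphenyl)methanol F2. Friedel–Crafts reaction of F2 with anisole (10) under catalytic FeCl3 in CH2Cl2 should give 3-[bis(4-methoxyphenyl)methyl]-2-bromo-4-(4-methoxyphenyl)-1-methylbenzene F3. Sonogashira coupling of F3 with 8 under the conditions of step 5 would then give 12. Four steps replace steps 3 to 6, so the count is unchanged; the price is a more crowded alkynylation.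

**Step 1.**
- What may go wrong: silver-promoted protodecarboxylation of the 2,6-disubstituted acid at the reaction temperature, or insertion of adventitious zerovalent palladium into the C–Br bond.
- Fallback: the C–H arylation is split into halogenation and cross-coupling. It sets out from 1 and returns at 3. Carboxylate-directed ortho-iodination of 1 (Pd(OAc)2, PhI(OAc)2, I2, DMF) should give 2-bromo-6-iodo-3-methylbenzoic acid F4. Its C–I bond would then be coupled selectively with boronic acid 6 (Pd(PPh3)4, K2CO3, dioxane/H2O) to give 3.

**Step 5.**
- What may go wrong: slow oxidative addition into the bromide between the methyl and the anisylmethyl group, so that oligomerisation of alkyne 8 consumes the coupling partner.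
- Fallback: the polarity of the coupling is reversed so that the crowded partner is the alkyne. It sets out from 7 and returns at 9. Bromine–lithium exchange of 7 with n-butyllithium in THF at −78 °C and quenching with DMF should give 2-(4-methoxybenzyl)-3-(4-methoxyphenyl)-6-methylbenzaldehyde F5. Ohira–Bestmann homologation (dimethyl (1-diazo-2-oxopropyl)phosphonate, K2CO3, MeOH) should give 2-ethynyl-3-(4-methoxybenzyl)-4-(4-methoxyphenyl)-1-methylbenzene F6. Sonogashira coupling of F6 with 4-iodoanisole (2) (PdCl2(PPh3)2, CuI, Et3N) would then give 9.

**Step 8.**
- What may go wrong: unselective oxidation of the free phenols of rings B and E, or acid-promoted ring closure of the hydroxytrityl cation onto ring B before it loses its proton.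
- Fallback: the oxidation level is set before the phenols are freed. It sets out from 12 and returns at 14, replacing steps 7 and 8. Hydride abstraction from 12 with DDQ in wet CH2Cl2 should give [6-(4-methoxyphenyl)-2-[(4-methoxyphenyl)ethynyl]-3-methylphenyl]bis(4-methoxyphenyl)methanol F7. Treatment of F7 with BBr3 in CH2Cl2 cleaves the four ethers, and the 4-hydroxytriaryl carbinol loses water on work-up to give 14 directly.

## Further compounds

F1 | step 6 | 2-bromo-6-(4-methoxyphenyl)-3-methylbenzaldehyde | Cc1ccc(-c2ccc(OC)cc2)c(C=O)c1Br
F2 | step 6 | [2-bromo-6-(4-methoxyphenyl)-3-methylphenyl](4-methoxyphenyl)methanol (racemic) | Cc1ccc(-c2ccc(OC)cc2)c(C(O)c2ccc(OC)cc2)c1Br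
F3 | step 6 | 3-[bis(4-methoxyphenyl)methyl]-2-bromo-4-(4-methoxyphenyl)-1-methylbenzene | Cc1ccc(-c2ccc(OC)cc2)c(C(c2ccc(OC)cc2)c2ccc(OC)cc2)c1Br
F4 | step 1 | 2-bromo-6-iodo-3-methylbenzoic acid | Cc1ccc(I)c(C(=O)O)c1Br
F5 | step 5 | 2-(4-methoxybenzyl)-3-(4-methoxyphenyl)-6-methylbenzaldehyde | Cc1ccc(-c2ccc(OC)cc2)c(Cc2ccc(OC)cc2)c1C=O
F6 | step 5 | 2-ethynyl-3-(4-methoxybenzyl)-4-(4-methoxyphenyl)-1-methylbenzene | Cc1ccc(-c2ccc(OC)cc2)c(Cc2ccc(OC)cc2)c1C#C
F7 | step 8 | [6-(4-methoxyphenyl)-2-[(4-methoxyphenyl)ethynyl]-3-methylphenyl]bis(4-methoxyphenyl)methanol | Cc1ccc(-c2ccc(OC)cc2)c(C(O)(c2ccc(OC)cc2)c2ccc(OC)cc2)c1C#Cc1ccc(OC)cc1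
A1 | alternative 1 | 1-methoxy-1,3-bis(trimethylsilyloxy)penta-1,3-diene (double-bond geometry left open) | COC(O[Si](C)(C)C)=CC(O[Si](C)(C)C)=CC
A2 | alternative 1 | 3,3-dimethoxy-1-(4-methoxyphenyl)propan-1-one | COc1ccc(C(=O)CC(OC)OC)cc1
A3 | alternative 1 | methyl 2-hydroxy-6-(4-methoxyphenyl)-3-methylbenzoate | COC(=O)c1c(O)c(C)ccc1-c1ccc(OC)cc1
A4 | alternative 2 | 2-bromo-6-(4-methoxyphenyl)-3-methylbenzoic acid | Cc1ccc(-c2ccc(OC)cc2)c(C(=O)O)c1Br
A5 | alternative 2 | [2-bromo-6-(4-methoxyphenyl)-3-methylphenyl]bis(4-methoxyphenyl)methanol | Cc1ccc(-c2ccc(OC)cc2)c(C(O)(c2ccc(OC)cc2)c2ccc(OC)cc2)c1Br
A6 | alternative 3 | (E)-1-methoxy-4-(pent-1-en-3-yn-1-yl)benzene | COc1ccc(/C=C/C#CC)cc1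
A7 | alternative 3 | methyl 5-(4-methoxyphenyl)penta-2,4-diynoate | COC(=O)C#CC#Cc1ccc(OC)cc1
A8 | alternative 3 | methyl 6-(4-methoxyphenyl)-2-[(4-methoxyphenyl)ethynyl]-3-methylbenzoate | COC(=O)c1c(-c2ccc(OC)cc2)ccc(C)c1C#Cc1ccc(OC)cc1
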